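**Retrosynthetic overview**

1. The oxirane is made last, by hydroxyl-directed epoxidation of the C1=C2 vinyl group of elemanolide 20.
2. The cyclohexane ring (C5, C10) comes from a Cope rearrangement of the 15-oxo-germacra-1(10),4-dienolide 19, triggered by oxidising the C15 alcohol of 18.
3. The 10-membered ring is closed at C6–C7, the bond formed in germacrane biosynthesis, by a Lewis-acid allylsilane–enal cyclisation of 14; this sets C6 and C7.
4. The lactone ring is brought in preformed: a vinylogous aldol of 3-bromobutenolide 8 with enal 5 sets C8 and C9, and a Negishi coupling then installs the CH2SiMe3 group.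
5. Enal 5 comes from iron-catalysed syn-carbomagnesiation of butynediol mono-ether 1 and cross-metathesis with methacrolein. Ring order: lactone (preformed), 10-membered carbocycle, cyclohexane, oxirane.

Assumption: 1, 2 and 12 are bought (2 and 12 as ethereal solutions); locants C1–C15 for 15–21 follow germacrane/elemane numbering (C12 lactone carbonyl, C13 exocyclic methylene, C14/C15 the one-carbon branches on C10/C4).

**Step 1**
Reactants: 1 4-[(tert-butyldimethylsilyl)oxy]but-2-yn-1-ol; 2 but-3-en-1-ylmagnesium bromide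
Product: 3 (2Z)-3-{[(tert-butyldimethylsilyl)oxy]methyl}hepta-2,6-dien-1-ol
Conditions: Fe(acac)3 (15 mol%), 2 (4 equiv), THF, −78 → 0 °C; then H2O
Reagents that add atoms: but-3-en-1-ylmagnesium bromide 2, C=CCC[Mg]Br
Why: Alkoxide-directed iron-catalysed syn-carbomagnesiation of a propargylic alcohol puts the butenyl group on the alkyne carbon remote from the free hydroxyl and magnesium on the near carbon from the same side, so protonation leaves CH2OH and CH2OTBS cis (2Z), the geometry needed for the ring-trans C4=C5 bond.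

**Step 2**
Reactants: 3 (2Z)-3-{[(tert-butyldimethylsilyl)oxy]methyl}hepta-2,6-dien-1-ol; 4 methacrolein
Product: 5 (2E,6Z)-6-{[(tert-butyldimethylsilyl)oxy]methyl}-8-hydroxy-2-methylocta-2,6-dienal
Conditions: 4 (10 equiv), second-generation Hoveyda–Grubbs catalyst (5 mol%), CH2Cl2, 40 °C
Reagents that add atoms: methacrolein 4, C=C(C)C=O
Why: Olefin cross-metathesis of the terminal alkene with excess methacrolein gives the trisubstituted enal as the thermodynamic E isomer (the later 1(10)E bond), while the trisubstituted C4=C5 bond does not react.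

**Step 3**
Reactants: 6 furan-2(5H)-one
Product: 8 3-bromofuran-2(5H)-one, via trans-3,4-dibromodihydrofuran-2(3H)-one 7 (not isolated)
Conditions: Br2, CH2Cl2, 0 °C → rt; then Et3N, 0 °C
Reagents that add atoms: bromine, BrBr
Why: Bromination–dehydrobromination: anti addition of Br2 followed by base-induced loss of HBr (acidic α-hydrogen, β-bromide leaves) gives the α-bromobutenolide.

**Step 4**
Reactants: 5 (2E,6Z)-6-{[(tert-butyldimethylsilyl)oxy]methyl}-8-hydroxy-2-methylocta-2,6-dienal; 8 3-bromofuran-2(5H)-one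
Product: 9 (5R)-3-bromo-5-[(1S,2E,6Z)-6-{[(tert-butyldimethylsilyl)oxy]methyl}-1,8-dihydroxy-2-methylocta-2,6-dien-1-yl]furan-2(5H)-one
Conditions: 8 (2 equiv), cinchona-derived tertiary-amine squaramide (10 mol%; the pseudoenantiomer giving the 5R,1′S adduct), CH2Cl2, 0 °C
Reagents that add atoms: 3-bromofuran-2(5H)-one 8, O=C1OCC=C1Br
Why: Direct asymmetric vinylogous aldol reaction: the amine forms the 2-oxyfuran dienolate of 8 (bromine raises the γ-acidity), the squaramide binds the enal, and γ-attack through the anti-selective hydrogen-bonded transition state sets C8 (R) and C9 (S) under catalyst control.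

**Step 5**
Reactants: 9 (5R)-3-bromo-5-[(1S,2E,6Z)-6-{[(tert-butyldimethylsilyl)oxy]methyl}-1,8-dihydroxy-2-methylocta-2,6-dien-1-yl]furan-2(5H)-one
Product: 10 (2Z,6E,8S)-8-[(2R)-4-bromo-5-oxo-2,5-dihydrofuran-2-yl]-3-{[(tert-butyldimethylsilyl)oxy]methyl}-8-hydroxy-7-methylocta-2,6-dienal
Conditions: TEMPO (10 mol%), PhI(OAc)2 (1.1 equiv), CH2Cl2, rt
Reagents that add atoms: none
Why: Oxoammonium (TEMPO/PhI(OAc)2) oxidation takes the primary allylic alcohol in preference to the hindered secondary one and does not isomerise the Z-enal, so C6 is unmasked as the aldehyde without a protecting group.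

**Step 6**
Reactants: 10 (2Z,6E,8S)-8-[(2R)-4-bromo-5-oxo-2,5-dihydrofuran-2-yl]-3-{[(tert-butyldimethylsilyl)oxy]methyl}-8-hydroxy-7-methylocta-2,6-dienal
Product: 11 (2Z,6E,8S)-8-[(2R)-4-bromo-5-oxo-2,5-dihydrofuran-2-yl]-8-[(tert-butyldimethylsilyl)oxy]-3-{[(tert-butyldimethylsilyl)oxy]methyl}-7-methylocta-2,6-dienal
Conditions: TBSOTf, 2,6-lutidine, CH2Cl2, −78 °C
Reagents that add atoms: tert-butyldimethylsilyl trifluoromethanesulfonate, CC(C)(C)[Si](C)(C)OS(=O)(=O)C(F)(F)F
Why: Silyl ether formation masks the C9 hydroxyl before the allylsilane is present (a silyl triflate would otherwise trigger its addition), so that only O6 is free for acylation later.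

**Step 7**
Reactants: 11 (2Z,6E,8S)-8-[(2R)-4-bromo-5-oxo-2,5-dihydrofuran-2-yl]-8-[(tert-butyldimethylsilyl)oxy]-3-{[(tert-butyldimethylsilyl)oxy]methyl}-7-methylocta-2,6-dienal; 12 [(trimethylsilyl)methyl]magnesium chloride
Product: 14 (2Z,6E,8S)-8-[(tert-butyldimethylsilyl)oxy]-3-{[(tert-butyldimethylsilyl)oxy]methyl}-7-methyl-8-{(2R)-5-oxo-4-[(trimethylsilyl)methyl]-2,5-dihydrofuran-2-yl}octa-2,6-dienal, via [(trimethylsilyl)methyl]zinc chloride 13 (not isolated)
Conditions: 12 (1.5 equiv), ZnCl2 (1.6 equiv), THF, 0 °C; then 11, Pd(PPh3)4 (5 mol%), THF, rt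
Reagents that add atoms: [(trimethylsilyl)methyl]magnesium chloride 12, C[Si](C)(C)C[Mg]Cl (transferred as zinc reagent 13, C[Si](C)(C)C[Zn]Cl)
Why: Negishi coupling of the α-bromobutenolide with an alkylzinc that has no β-hydrogen gives the β-carbonyl allylsilane; the organozinc leaves the enal and the lactone untouched.

**Step 8**
Reactants: 14 (2Z,6E,8S)-8-[(tert-butyldimethylsilyl)oxy]-3-{[(tert-butyldimethylsilyl)oxy]methyl}-7-methyl-8-{(2R)-5-oxo-4-[(trimethylsilyl)methyl]-2,5-dihydrofuran-2-yl}octa-2,6-dienal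
Product: 15 (1(10)E,4Z,6S,7S,8R,9S)-9,15-bis[(tert-butyldimethylsilyl)oxy]-6-hydroxygermacra-1(10),4,11(13)-trien-12,8-olide
Conditions: BF3·OEt2 (3 equiv), CH2Cl2 (1 mM, slow addition of 14), −78 °C; then aq. NaHCO3 at −78 °C
Reagents that add atoms: none
Why: Proposed new method: BF3 makes the enal carbon C6 the electrophile and the butenolide π-bond attacks through C7 with loss of Me3Si+ from C13 (the polarity of the enzymatic C6–C7 closure, silicon in place of the proton), and an open transition state with approach anti to the C8 side chain should give the trans-fused lactone and the 6,7-syn alcohol, i.e. (6S,7S), whereas a closed chair allylmetal transition state would give 6R; the closest known reaction is the intramolecular Hosomi–Sakurai cyclisation of ω-formyl 2-(alkoxycarbonyl)allylsilanes to ring-fused α-methylene-γ-butyrolactones.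

**Step 9**
Reactants: 15 (1(10)E,4Z,6S,7S,8R,9S)-9,15-bis[(tert-butyldimethylsilyl)oxy]-6-hydroxygermacra-1(10),4,11(13)-trien-12,8-olide; 16 (2S)-2-methylbutanoic anhydride
Product: 17 (1(10)E,4Z,6S,7S,8R,9S)-9,15-bis[(tert-butyldimethylsilyl)oxy]-6-{[(2S)-2-methylbutanoyl]oxy}germacra-1(10),4,11(13)-trien-12,8-olide
Conditions: 16 (2 equiv), DMAP (0.2 equiv), pyridine, CH2Cl2, 0 °C → rt
Reagents that add atoms: (2S)-2-methylbutanoic anhydride 16, CC[C@H](C)C(=O)OC(=O)[C@@H](C)CC
Why: DMAP-catalysed acylation of the only free hydroxyl proceeds with retention at C6, and the symmetric anhydride of the commercial (S)-acid carries the side-chain stereocentre in without a ketene-prone acid chloride.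

**Step 10**
Reactants: 17 (1(10)E,4Z,6S,7S,8R,9S)-9,15-bis[(tert-butyldimethylsilyl)oxy]-6-{[(2S)-2-methylbutanoyl]oxy}germacra-1(10),4,11(13)-trien-12,8-olide
Product: 18 (1(10)E,4Z,6S,7S,8R,9S)-9,15-dihydroxy-6-{[(2S)-2-methylbutanoyl]oxy}germacra-1(10),4,11(13)-trien-12,8-olide
Conditions: HF·pyridine, pyridine, THF, 0 °C → rt
Reagents that add atoms: none
Why: Buffered fluoride desilylation removes both silyl ethers without touching the ester, the α-methylene lactone or the 1,5-diene.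

**Step 11**
Reactants: 18 (1(10)E,4Z,6S,7S,8R,9S)-9,15-dihydroxy-6-{[(2S)-2-methylbutanoyl]oxy}germacra-1(10),4,11(13)-trien-12,8-olide
Product: 20 (5R,6S,7S,8R,9S,10S)-9-hydroxy-6-{[(2S)-2-methylbutanoyl]oxy}-15-oxoelema-1,3,11(13)-trien-12,8-olide, via (1(10)E,4Z,6S,7S,8R,9S)-9-hydroxy-6-{[(2S)-2-methylbutanoyl]oxy}-15-oxogermacra-1(10),4,11(13)-trien-12,8-olide 19 (not isolated)
Conditions: TEMPO (10 mol%), PhI(OAc)2 (1.1 equiv), CH2Cl2, rt; then PhMe, 80 °C
Reagents that add atoms: none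
Why: Selective oxidation of the primary allylic C15 alcohol gives the 4-formyl E,E-cyclodeca-1,5-diene, which undergoes the [3,3] Cope rearrangement through the chair transition state of the crossed conformer (C14 and C15 both on the β face); this turns the two olefin geometries into C10 (S, β-methyl) and C5 (R, α-hydrogen), driven by relief of ring strain and a planar conjugated acrolein.

**Step 12**
Reactants: 20 (5R,6S,7S,8R,9S,10S)-9-hydroxy-6-{[(2S)-2-methylbutanoyl]oxy}-15-oxoelema-1,3,11(13)-trien-12,8-olide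
Product: 21 (1R,5R,6S,7S,8R,9S,10S)-1,2-epoxy-9-hydroxy-6-{[(2S)-2-methylbutanoyl]oxy}-15-oxoelema-3,11(13)-dien-12,8-olide (CNP0593558.1)
Conditions: VO(Oi-Pr)3 (5 mol%), chiral C2-symmetric bishydroxamic acid ligand (6 mol%; enantiomer chosen for the 1R epoxide), cumene hydroperoxide (1.5 equiv), PhMe, 0 °C → rt
Reagents that add atoms: cumene hydroperoxide, CC(C)(OO)c1ccccc1
Why: Hydroxyl-directed vanadium-catalysed asymmetric epoxidation of a homoallylic alcohol: the vanadate ester of the axial 9-OH delivers oxygen only to the neighbouring vinyl group (the enal and methylene lactone are electron-poor and out of reach), and the chiral ligand sets C1 (R).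

**Compound list**

1 | 4-[(tert-butyldimethylsilyl)oxy]but-2-yn-1-ol | OCC#CCO[Si](C)(C)C(C)(C)C | starting material
2 | but-3-en-1-ylmagnesium bromide | C=CCC[Mg]Br | starting material
3 | (2Z)-3-{[(tert-butyldimethylsilyl)oxy]methyl}hepta-2,6-dien-1-ol | OC/C=C(\CO[Si](C)(C)C(C)(C)C)CCC=C | intermediate
4 | methacrolein | C=C(C)C=O | starting material
5 | (2E,6Z)-6-{[(tert-butyldimethylsilyl)oxy]methyl}-8-hydroxy-2-methylocta-2,6-dienal | OC/C=C(\CO[Si](C)(C)C(C)(C)C)CC/C=C(\C)C=O | intermediate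
6 | furan-2(5H)-one | O=C1OCC=C1 | starting material
7 | trans-3,4-dibromodihydrofuran-2(3H)-one (racemic, one enantiomer drawn) | O=C1OC[C@H](Br)[C@H]1Br | intermediate
8 | 3-bromofuran-2(5H)-one | O=C1OCC=C1Br | intermediate
9 | (5R)-3-bromo-5-[(1S,2E,6Z)-6-{[(tert-butyldimethylsilyl)oxy]methyl}-1,8-dihydroxy-2-methylocta-2,6-dien-1-yl]furan-2(5H)-one | O=C1O[C@@H]([C@@H](O)/C(C)=C/CC/C(CO[Si](C)(C)C(C)(C)C)=C/CO)C=C1Br | intermediate
10 | (2Z,6E,8S)-8-[(2R)-4-bromo-5-oxo-2,5-dihydrofuran-2-yl]-3-{[(tert-butyldimethylsilyl)oxy]methyl}-8-hydroxy-7-methylocta-2,6-dienal | O=C1O[C@@H]([C@@H](O)/C(C)=C/CC/C(CO[Si](C)(C)C(C)(C)C)=C/C=O)C=C1Br | intermediate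
11 | (2Z,6E,8S)-8-[(2R)-4-bromo-5-oxo-2,5-dihydrofuran-2-yl]-8-[(tert-butyldimethylsilyl)oxy]-3-{[(tert-butyldimethylsilyl)oxy]methyl}-7-methylocta-2,6-dienal | O=C1O[C@@H]([C@@H](O[Si](C)(C)C(C)(C)C)/C(C)=C/CC/C(CO[Si](C)(C)C(C)(C)C)=C/C=O)C=C1Br | intermediate
12 | [(trimethylsilyl)methyl]magnesium chloride | C[Si](C)(C)C[Mg]Cl | starting material
13 | [(trimethylsilyl)methyl]zinc chloride | C[Si](C)(C)C[Zn]Cl | intermediate
14 | (2Z,6E,8S)-8-[(tert-butyldimethylsilyl)oxy]-3-{[(tert-butyldimethylsilyl)oxy]methyl}-7-methyl-8-{(2R)-5-oxo-4-[(trimethylsilyl)methyl]-2,5-dihydrofuran-2-yl}octa-2,6-dienal | O=C1O[C@@H]([C@@H](O[Si](C)(C)C(C)(C)C)/C(C)=C/CC/C(CO[Si](C)(C)C(C)(C)C)=C/C=O)C=C1C[Si](C)(C)C | intermediate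
15 | (1(10)E,4Z,6S,7S,8R,9S)-9,15-bis[(tert-butyldimethylsilyl)oxy]-6-hydroxygermacra-1(10),4,11(13)-trien-12,8-olide | C=C1C(=O)O[C@@H]2[C@@H]1[C@@H](O)/C=C(\CO[Si](C)(C)C(C)(C)C)CC/C=C(\C)[C@@H]2O[Si](C)(C)C(C)(C)C | intermediate
16 | (2S)-2-methylbutanoic anhydride | CC[C@H](C)C(=O)OC(=O)[C@@H](C)CC | starting material
17 | (1(10)E,4Z,6S,7S,8R,9S)-9,15-bis[(tert-butyldimethylsilyl)oxy]-6-{[(2S)-2-methylbutanoyl]oxy}germacra-1(10),4,11(13)-trien-12,8-olide | C=C1C(=O)O[C@@H]2[C@@H]1[C@@H](OC(=O)[C@@H](C)CC)/C=C(\CO[Si](C)(C)C(C)(C)C)CC/C=C(\C)[C@@H]2O[Si](C)(C)C(C)(C)C | intermediate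
18 | (1(10)E,4Z,6S,7S,8R,9S)-9,15-dihydroxy-6-{[(2S)-2-methylbutanoyl]oxy}germacra-1(10),4,11(13)-trien-12,8-olide | C=C1C(=O)O[C@@H]2[C@@H]1[C@@H](OC(=O)[C@@H](C)CC)/C=C(\CO)CC/C=C(\C)[C@@H]2O | intermediate
19 | (1(10)E,4Z,6S,7S,8R,9S)-9-hydroxy-6-{[(2S)-2-methylbutanoyl]oxy}-15-oxogermacra-1(10),4,11(13)-trien-12,8-olide | C=C1C(=O)O[C@@H]2[C@@H]1[C@@H](OC(=O)[C@@H](C)CC)/C=C(\C=O)CC/C=C(\C)[C@@H]2O | intermediate
20 | (5R,6S,7S,8R,9S,10S)-9-hydroxy-6-{[(2S)-2-methylbutanoyl]oxy}-15-oxoelema-1,3,11(13)-trien-12,8-olide | C=C1C(=O)O[C@@H]2[C@@H]1[C@@H](OC(=O)[C@@H](C)CC)[C@@H](C(=C)C=O)[C@](C)(C=C)[C@@H]2O | intermediate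
21 | (1R,5R,6S,7S,8R,9S,10S)-1,2-epoxy-9-hydroxy-6-{[(2S)-2-methylbutanoyl]oxy}-15-oxoelema-3,11(13)-dien-12,8-olide (CNP0593558.1) | C=C1C(=O)O[C@@H]2[C@@H]1[C@@H](OC(=O)[C@@H](C)CC)[C@@H](C(=C)C=O)[C@](C)([C@@H]1CO1)[C@@H]2O | target

**Totals and risks**

Total step count: 12. Longest linear sequence: 11 steps (steps 1, 2 and 4–12; step 3 is a one-step side branch).

Steps most likely to fail:

1. Step 8, the C6–C7 ring closure. The β-carbonyl allylsilane is a weak nucleophile, a 10-membered ring has to form, the Lewis acid can trigger transannular cyclisation of the germacradiene, and the ring may impose the 6-epimer or the cis-fused lactone. The fallback sets out from 11 and comes back at 17. Stille coupling of 11 with (tributylstannyl)methanol (Pd(PPh3)4, dioxane, 80 °C) gives (2Z,6E,8S)-8-[(tert-butyldimethylsilyl)oxy]-3-{[(tert-butyldimethylsilyl)oxy]methyl}-8-[(2R)-4-(hydroxymethyl)-5-oxo-2,5-dihydrofuran-2-yl]-7-methylocta-2,6-dienal F1. PBr3 in Et2O at 0 °C converts it to the bromomethyl butenolide F2. A Nozaki–Hiyama–Kishi macrocyclisation with CrCl2 (divalent chromium) in THF/DMF at high dilution closes the same C6–C7 bond through the closed chair transition state, which is expected to give the C6 epimer, (6R)-9,15-bis[(tert-butyldimethylsilyl)oxy]-6-hydroxygermacra-1(10),4,11(13)-trien-12,8-olide F3. Mitsunobu esterification of F3 with (2S)-2-methylbutanoic acid (PPh3, DIAD, PhMe, 0 °C) inverts C6 and gives 17 directly.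

2. Step 4, the vinylogous aldol. The acceptor is an α-branched enal, the 3-bromofuranone is not a standard donor, and both anti selectivity and ee are untested on this pair. The fallback sets out from 8 (with 5) and comes back at 9. Compound 8 is converted with TMSOTf/Et3N into the preformed silyl dienol ether 3-bromo-2-(trimethylsilyloxy)furan F4. F4 is added to 5 in a Mukaiyama-type vinylogous aldol under chiral ion-pair catalysis (cinchona thiourea ammonium carboxylate, anti-selective; the primary hydroxyl of 5 is silylated in passing). Mild acidic work-up gives 9. If needed the minor syn isomer is removed by chromatography.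

3. Step 12, the epoxidation. Facial selectivity at a vinyl group on a quaternary carbon is hard to predict, and the catalyst may be mismatched with the substrate. The fallback sets out from 20 and comes back at 21. Unselective epoxidation of the vinyl group with dimethyldioxirane (acetone, 0 °C) gives 21 together with its C1 epimer, (1S)-1,2-epoxy-9-hydroxy-6-{[(2S)-2-methylbutanoyl]oxy}-15-oxoelema-3,11(13)-dien-12,8-olide F5. Hydrolytic kinetic resolution with Jacobsen's [N,N′-bis(3,5-di-tert-butylsalicylidene)cyclohexane-1,2-diaminato]cobalt acetate, (salen)Co(OAc) (trivalent cobalt; the enantiomer that opens the 1S epoxide), and 0.55 equiv of water per mole of F5 converts F5 into the (1S)-1,2-diol F6. Compound 21 is left untouched and is separated by chromatography.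

**Further compounds**

F1 | step 8 | (2Z,6E,8S)-8-[(tert-butyldimethylsilyl)oxy]-3-{[(tert-butyldimethylsilyl)oxy]methyl}-8-[(2R)-4-(hydroxymethyl)-5-oxo-2,5-dihydrofuran-2-yl]-7-methylocta-2,6-dienal | O=C1O[C@@H]([C@@H](O[Si](C)(C)C(C)(C)C)/C(C)=C/CC/C(CO[Si](C)(C)C(C)(C)C)=C/C=O)C=C1CO
F2 | step 8 | (2Z,6E,8S)-8-[(2R)-4-(bromomethyl)-5-oxo-2,5-dihydrofuran-2-yl]-8-[(tert-butyldimethylsilyl)oxy]-3-{[(tert-butyldimethylsilyl)oxy]methyl}-7-methylocta-2,6-dienal | O=C1O[C@@H]([C@@H](O[Si](C)(C)C(C)(C)C)/C(C)=C/CC/C(CO[Si](C)(C)C(C)(C)C)=C/C=O)C=C1CBr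
F3 | step 8 | (1(10)E,4Z,6R,7S,8R,9S)-9,15-bis[(tert-butyldimethylsilyl)oxy]-6-hydroxygermacra-1(10),4,11(13)-trien-12,8-olide | C=C1C(=O)O[C@@H]2[C@@H]1[C@H](O)/C=C(\CO[Si](C)(C)C(C)(C)C)CC/C=C(\C)[C@@H]2O[Si](C)(C)C(C)(C)C
F4 | step 4 | 3-bromo-2-(trimethylsilyloxy)furan | C[Si](C)(C)Oc1occc1Br
F5 | step 12 | (1S,5R,6S,7S,8R,9S,10S)-1,2-epoxy-9-hydroxy-6-{[(2S)-2-methylbutanoyl]oxy}-15-oxoelema-3,11(13)-dien-12,8-olide | C=C1C(=O)O[C@@H]2[C@@H]1[C@@H](OC(=O)[C@@H](C)CC)[C@@H](C(=C)C=O)[C@](C)([C@H]1CO1)[C@@H]2O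
F6 | step 12 | (1S,5R,6S,7S,8R,9S,10R)-1,2,9-trihydroxy-6-{[(2S)-2-methylbutanoyl]oxy}-15-oxoelema-3,11(13)-dien-12,8-olide | C=C1C(=O)O[C@@H]2[C@@H]1[C@@H](OC(=O)[C@@H](C)CC)[C@@H](C(=C)C=O)[C@](C)([C@H](O)CO)[C@@H]2O
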